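## Retrosynthetic overview

1. The last step removes one methyl group from each ring. The target comes from meso-1,4-bis(4-hydroxy-3,5-dimethoxyphenyl)-2,3-dimethylbutane, in which the extra OMe is a temporary blocking group.
2. The chain is hidden in a temporary ring at a higher oxidation level. Chain carbons C7-C8(Me)-C8'(Me)-C7' correspond to C2-C3-C4-C5 of a 2,5-diaryl-3,4-dimethylfuran; cis-hydrogenation sets the meso pair and benzylic hydrogenolysis removes the ring oxygen.
3. Key disconnection: both aryl C1-C7 bonds are made in one twofold dehydrogenative (C-H/C-H) anodic coupling of 3,4-dimethylfuran and two molecules of 2,6-dimethoxyphenol. This unites two nucleophilic carbons by oxidation.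
4. Enabling feature: in each benzene ring C1 is para to the C4 hydroxyl, and both ortho carbons C3 and C5 bear oxygen, so the phenoxyl radical can bond only at C1. The mirror-symmetric chain puts its methyl-bearing carbons C8/C8' on the furan beta positions, so only the two alpha carbons (future C7/C7') are free.
5. Ring order: both benzene rings are bought intact. The only ring made is the temporary furan (steps 1-2, from 2,3-dimethylmaleic anhydride), and it is opened again in step 4.

Key step: step 3

Remark on the chemistry: because the two aryl groups are identical, the (2R,3S) pair in the SMILES describes the achiral meso compound. Only the relative configuration has to be set.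

## Route

Step 1
Reactants: 1 2,3-dimethylmaleic anhydride
Product: 2 3,4-dimethylfuran-2(5H)-one
Conditions: NaBH4, THF, 0 °C to rt; then 2 M HCl
Reagents that add atoms: none
Why: This is the borohydride reduction of a cyclic anhydride to a lactone, in which two hydrides take one of the two equivalent carbonyl groups to the hydroxy carboxylate, acid closes the butenolide, and the tetrasubstituted C=C bond resists conjugate reduction.

Step 2
Reactants: 2 3,4-dimethylfuran-2(5H)-one
Product: 4 3,4-dimethylfuran, via lactol 3 (not isolated)
Conditions: i-Bu2AlH, CH2Cl2, −78 °C; then 2 M HCl, 0 °C to rt; fractional distillation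
Reagents that add atoms: none
Why: This is the standard butenolide-to-furan conversion, in which partial reduction stops at the aluminium lactolate at low temperature and acid work-up dehydrates lactol 3, driven by aromatisation.

Step 3
Reactants: 4 3,4-dimethylfuran; 5 2,6-dimethoxyphenol (syringol; two molecules enter the product, 3 equiv used)
Product: 7 4,4'-(3,4-dimethylfuran-2,5-diyl)bis(2,6-dimethoxyphenol), via monoarylfuran 6 (not isolated)
Conditions: undivided cell, boron-doped diamond anode and cathode, constant current (about 5 mA cm−2, about 2.5 F per new C-C bond), Bu3MeN(O3SOMe) (0.1 M), (CF3)2CHOH, 25 °C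
Reagents that add atoms: none
Why: Proposed new method: at the anode the component that is easiest to oxidise, phenol 5, should lose an electron and a proton to give a phenoxyl radical whose spin sits on O, on C2 and C6 (both blocked by OMe) and on the free para carbon C4, and the nucleophilic alpha carbon of furan 4 (beta carbons blocked by methyl, the developing cation stabilised by the ring oxygen and the adjacent methyl group) bonds to that carbon, after which a second electron and two protons are lost and both rings re-aromatise to 6. Compound 6 is a still better donor whose free furan alpha carbon carries the highest electron density and, after oxidation, spin density, so it is joined to the para carbon of a second phenoxyl radical (as nucleophile or by radical-radical combination, both pairings giving the same bond) to give 7, and this second event unites the aryl-bearing four-carbon chain precursor with the second ring. The closest known reaction types are the anodic dehydrogenative cross-coupling of phenols with arenes and, once or twice, with thiophenes at boron-doped diamond in this solvent, and the oxidative para cross-coupling of 2,6-disubstituted phenols with electron-rich arenes; new here are a simple furan as partner and the twofold para mode. No ring is closed and no stereocentre is formed, since the chain carbons stay planar until step 4. The step needs site selectivity, which the substrates secure because each partner offers only one kind of reactive C-H bond, and it needs cross- over homo-coupling, which rests on the hydrogen-bonding solvent lowering the nucleophilicity of neutral 5 (its para carbon is meta to both OMe groups) below that of the furan, and on the excess of 5 that keeps oxidised 6 from meeting itself. Over-oxidation of 7 to its extended quinone should be repaired at the cathode of the undivided cell and, for any rest, by the hydrogenation of step 4.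

Step 4
Reactants: 7 4,4'-(3,4-dimethylfuran-2,5-diyl)bis(2,6-dimethoxyphenol)
Product: 9 meso-(2R,3S)-1,4-bis(4-hydroxy-3,5-dimethoxyphenyl)-2,3-dimethylbutane, via all-cis tetrahydrofuran 8 (not isolated)
Conditions: H2 (5 bar), Pd/C (10 wt% Pd), AcOH, 50 °C
Reagents that add atoms: none
Why: In this furan hydrogenation/benzylic hydrogenolysis sequence, well established for 2,5-diaryl-3,4-dimethylfurans, hydrogen is delivered to the one face of the flat furan that lies on the metal surface, which gives all-cis 8 with the two methyl groups cis and so sets both stereocentres as the meso R,S pair, and the two p-hydroxybenzylic C-O bonds are then cleaved without touching the methyl-bearing carbons.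

Step 5
Reactants: 9 meso-(2R,3S)-1,4-bis(4-hydroxy-3,5-dimethoxyphenyl)-2,3-dimethylbutane
Product: 11 meso-(2R,3S)-1,4-bis(3,4-dihydroxy-5-methoxyphenyl)-2,3-dimethylbutane (target), via bis-o-quinone 10 (not isolated)
Conditions: IBX (2.2 equiv), DMF, 0 °C to rt, dark; then Na2S2O4, H2O, rt, under N2 (one pot)
Reagents that add atoms: IBX (2-iodoxybenzoic acid), O=C1OI(=O)(O)c2ccccc12 (one oxygen atom per ring)
Why: In this oxidative demethylation of 2-methoxyphenols each phenol binds pentavalent iodine, oxygen is delivered to an OMe-bearing ortho carbon, methanol is lost and the ring stops at the o-quinone (so only one of the two equivalent OMe groups per ring can go), and dithionite then reduces 10 to the bis-catechol while the remote stereocentres stay untouched.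

## Compound list

1 | 2,3-dimethylmaleic anhydride | CC1=C(C)C(=O)OC1=O | starting material
2 | 3,4-dimethylfuran-2(5H)-one | CC1=C(C)C(=O)OC1 | intermediate
3 | 3,4-dimethyl-2,5-dihydrofuran-2-ol (racemic lactol, not isolated) | CC1=C(C)C(O)OC1 | intermediate
4 | 3,4-dimethylfuran | Cc1cocc1C | intermediate
5 | 2,6-dimethoxyphenol (syringol) | COc1cccc(OC)c1O | starting material
6 | 4-(3,4-dimethylfuran-2-yl)-2,6-dimethoxyphenol (not isolated) | Cc1coc(-c2cc(OC)c(O)c(OC)c2)c1C | intermediate
7 | 4,4'-(3,4-dimethylfuran-2,5-diyl)bis(2,6-dimethoxyphenol) | Cc1c(C)c(-c2cc(OC)c(O)c(OC)c2)oc1-c3cc(OC)c(O)c(OC)c3 | intermediate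
8 | all-cis (2R,3S,4R,5S; meso) 2,5-bis(4-hydroxy-3,5-dimethoxyphenyl)-3,4-dimethyltetrahydrofuran (not isolated) | C[C@@H]1[C@H](C)[C@H](c2cc(OC)c(O)c(OC)c2)O[C@@H]1c3cc(OC)c(O)c(OC)c3 | intermediate
9 | meso-(2R,3S)-1,4-bis(4-hydroxy-3,5-dimethoxyphenyl)-2,3-dimethylbutane | COc1cc(C[C@@H](C)[C@@H](C)Cc2cc(OC)c(O)c(OC)c2)cc(OC)c1O | intermediate
10 | meso-5,5'-(2,3-dimethylbutane-1,4-diyl)bis(3-methoxycyclohexa-3,5-diene-1,2-dione) (not isolated) | COC1=CC(C[C@@H](C)[C@@H](C)CC2=CC(=O)C(=O)C(OC)=C2)=CC(=O)C1=O | intermediate
11 | meso-(2R,3S)-1,4-bis(3,4-dihydroxy-5-methoxyphenyl)-2,3-dimethylbutane | COc1cc(C[C@@H](C)[C@@H](C)Cc2cc(O)c(O)c(OC)c2)cc(O)c1O | target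

## Step count and risks

Total step count: 5. Longest linear sequence: 5 (1, 2, 4, 7, 9, 11).

**Risk 1 (step 3).** Several processes may outrun the cross-coupling:
- para-para homo-coupling of the phenoxyl radicals
- dimerisation of oxidised 6 through its free furan carbon
- breakdown of the volatile furan by acid or at the anode

The fallback uses known chemistry, makes the same bond, sets out from 5 and 4 and returns at 9. Para-bromination of 5 (NBS) gives 4-bromo-2,6-dimethoxyphenol F1. Benzylation (BnBr, K2CO3, DMF) gives 2-(benzyloxy)-5-bromo-1,3-dimethoxybenzene F2. A twofold palladium-catalysed direct C-H arylation of both alpha positions of 4 follows, by concerted metalation-deprotonation (Pd(OAc)2, PCy3·HBF4, pivalic acid, K2CO3, DMA, 110 °C, sealed tube). It gives 2,5-bis[4-(benzyloxy)-3,5-dimethoxyphenyl]-3,4-dimethylfuran F3. The conditions of step 4 then also cleave the benzyl ethers and deliver 9.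

**Risk 2 (step 4).** Three processes are of concern:
- Double-bond migration in a partly reduced dihydrofuran, or C-O cleavage at the enol ether stage to an epimerisable ketone, would erode the cis relationship of the methyl groups.
- The reduction may stall at 8.
- Acid-triggered ionisation of 8 may lead to Friedel-Crafts closure onto the other ring.

The fallback takes the stereocentres from the meso pool instead of making them. It forms the same bond, sets out from 5 (through aryl bromide F2, made as described above) and returns at 9. Purchased meso-2,3-dimethylsuccinic acid F4 is reduced (LiAlH4, THF) to meso-2,3-dimethylbutane-1,4-diol F5. An Appel-type iodination (I2, PPh3, imidazole) converts this into meso-1,4-diiodo-2,3-dimethylbutane F6. F6 is coupled twice with F2 by nickel-catalysed reductive cross-electrophile coupling (NiBr2(MeOCH2CH2OMe), 4,4'-di-tert-butyl-2,2'-bipyridine, Zn, DMA, 60 °C). This gives meso-1,4-bis[4-(benzyloxy)-3,5-dimethoxyphenyl]-2,3-dimethylbutane F7. Hydrogenolysis (H2, Pd/C, EtOAc/EtOH) gives 9.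

**Risk 3 (step 5).** The alkyl-o-quinone units of 10 may tautomerise to p-quinone methides and oligomerise before the reductive quench. The two rings may also convert unevenly.

The fallback differentiates the oxygen pattern before the coupling, sets out from 4 and returns at 11. Dakin oxidation (H2O2, NaOH) of purchased 5-bromo-2-hydroxy-3-methoxybenzaldehyde F8 gives 5-bromo-3-methoxybenzene-1,2-diol F9. Benzylation (BnBr, K2CO3, DMF) gives 1,2-bis(benzyloxy)-5-bromo-3-methoxybenzene F10. Twofold direct C-H arylation of 4, under the palladium conditions given above, gives 2,5-bis[3,4-bis(benzyloxy)-5-methoxyphenyl]-3,4-dimethylfuran F11. One hydrogenation (H2, Pd/C, AcOH, 50 °C) saturates the furan, cleaves the ring C-O bonds and removes all four benzyl groups to give 11.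

## Further compounds

F1 | step 3 | 4-bromo-2,6-dimethoxyphenol | COc1cc(Br)cc(OC)c1O
F2 | step 3 | 2-(benzyloxy)-5-bromo-1,3-dimethoxybenzene | COc1cc(Br)cc(OC)c1OCc2ccccc2
F3 | step 3 | 2,5-bis[4-(benzyloxy)-3,5-dimethoxyphenyl]-3,4-dimethylfuran | Cc1c(C)c(-c2cc(OC)c(OCc3ccccc3)c(OC)c2)oc1-c4cc(OC)c(OCc5ccccc5)c(OC)c4
F4 | step 4 | meso-2,3-dimethylsuccinic acid (purchased) | OC(=O)[C@@H](C)[C@@H](C)C(=O)O
F5 | step 4 | meso-2,3-dimethylbutane-1,4-diol | OC[C@@H](C)[C@@H](C)CO
F6 | step 4 | meso-1,4-diiodo-2,3-dimethylbutane | IC[C@@H](C)[C@@H](C)CI
F7 | step 4 | meso-1,4-bis[4-(benzyloxy)-3,5-dimethoxyphenyl]-2,3-dimethylbutane | COc1cc(C[C@@H](C)[C@@H](C)Cc2cc(OC)c(OCc3ccccc3)c(OC)c2)cc(OC)c1OCc4ccccc4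
F8 | step 5 | 5-bromo-2-hydroxy-3-methoxybenzaldehyde (purchased) | COc1cc(Br)cc(C=O)c1O
F9 | step 5 | 5-bromo-3-methoxybenzene-1,2-diol | COc1cc(Br)cc(O)c1O
F10 | step 5 | 1,2-bis(benzyloxy)-5-bromo-3-methoxybenzene | COc1cc(Br)cc(OCc2ccccc2)c1OCc3ccccc3
F11 | step 5 | 2,5-bis[3,4-bis(benzyloxy)-5-methoxyphenyl]-3,4-dimethylfuran | Cc1c(C)c(-c2cc(OC)c(OCc3ccccc3)c(OCc4ccccc4)c2)oc1-c5cc(OC)c(OCc6ccccc6)c(OCc7ccccc7)c5
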